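**Retrosynthetic overview**
1. Target 20 ⇐ (5R,6S)-5,6-epoxide 19 of (6'R)-α-carotene: acid opens C6–O and the oxygen held on C5 recloses on C8 (oxirane → 2,5-dihydrofuran), as in the natural 5,6-epoxide → 5,8-furanoid pathway.
2. 19 ⇐ (6'R)-α-carotene 17 by site- and face-selective catalytic epoxidation of C5=C6 on the intact C40 polyene, in the same operation.
3. 17 ⇐ C15 + C10 + C15: two successive Wittig reactions on 2,7-dimethylocta-2,4,6-trienedial.
4. The two C15 phosphonium salts ⇐ β-ionone and (R)-α-ionone (vinyl Grignard addition, then PPh3·HBr).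
5. Ring order: both cyclohexene rings are bought in the ionones (the ε ring already 6R); the oxirane and then the dihydrofuran are the only rings made, in the last step.

Assumption: (R)-(+)-α-ionone of ≥98% ee (natural flavour grade) and all-E 2,7-dimethylocta-2,4,6-trienedial are bought; carotenoid numbering is used (β end unprimed, ε end primed); all polyene work is done under argon in subdued light.

**Step 1**
Reactants: 1 (R)-(+)-α-ionone; 2 vinylmagnesium bromide
Product: 4 vinyl-α-ionol = (1E)-3-methyl-1-[(1R)-2,6,6-trimethylcyclohex-2-en-1-yl]penta-1,4-dien-3-ol (both C3 epimers), via bromomagnesium alkoxide 3 (not isolated)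
Conditions: CH2=CHMgBr (1.3 equiv), THF, −20 → 0 °C; then ice-water
Reagents that add atoms: vinylmagnesium bromide (2), C=C[Mg]Br
Why: Grignard 1,2-addition to the enone carbonyl at low temperature leaves the 6R centre untouched; the new carbinol centre forms unselectively and is erased in step 2.

**Step 2**
Reactants: 4 vinyl-α-ionol; 5 triphenylphosphine hydrobromide
Product: 6 [(2E,4E)-3-methyl-5-[(1R)-2,6,6-trimethylcyclohex-2-en-1-yl]penta-2,4-dien-1-yl]triphenylphosphonium bromide (ε-C15 salt)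
Conditions: PPh3·HBr (1.0 equiv), MeOH, 0 °C → rt, 16 h; crystallise (EtOAc) to the 2E,4E salt
Reagents that add atoms: triphenylphosphine hydrobromide (5), [Br-].[PH+](c1ccccc1)(c1ccccc1)c1ccccc1
Why: Allylic substitution with transposition (SN1′ type): the tertiary bis-allylic alcohol ionises to a pentadienyl cation that PPh3 captures at the unhindered terminus, and the mild acid leaves the ε-ring double bond and the 6R centre in place.

**Step 3**
Reactants: 7 β-ionone; 2 vinylmagnesium bromide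
Product: 9 vinyl-β-ionol = (1E)-3-methyl-1-(2,6,6-trimethylcyclohex-1-en-1-yl)penta-1,4-dien-3-ol (racemic), via bromomagnesium alkoxide 8 (not isolated)
Conditions: CH2=CHMgBr (1.3 equiv), THF, −20 → 0 °C; then ice-water
Reagents that add atoms: vinylmagnesium bromide (2), C=C[Mg]Br
Why: Grignard 1,2-addition to the ketone; the carbinol centre is lost in step 4.

**Step 4**
Reactants: 9 vinyl-β-ionol; 5 triphenylphosphine hydrobromide
Product: 10 [(2E,4E)-3-methyl-5-(2,6,6-trimethylcyclohex-1-en-1-yl)penta-2,4-dien-1-yl]triphenylphosphonium bromide (β-C15 salt)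
Conditions: PPh3·HBr (1.0 equiv), MeOH, 0 °C → rt, 16 h; crystallise
Reagents that add atoms: triphenylphosphine hydrobromide (5), [Br-].[PH+](c1ccccc1)(c1ccccc1)c1ccccc1
Why: The same SN1′-type allylic transposition as in step 2, the standard entry to the C15 Wittig salt.

**Step 5**
Reactants: 10 β-C15 salt; 11 (2E,4E,6E)-2,7-dimethylocta-2,4,6-trienedial
Product: 14 all-E 12'-apo-β-caroten-12'-al (C25 aldehyde), via β-C15 ylide 12 (not isolated), via 11Z aldehyde 13 (not isolated)
Conditions: 10 + 11 (2.5 equiv), CH2Cl2, 0 °C; NaOMe/MeOH (1.05 equiv) dropwise; → rt; then n-heptane, 80 °C, Ar, dark; chromatography (excess 11 recovered)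
Reagents that add atoms: none
Why: Wittig olefination with a semi-stabilised allylic ylide, held at mono-condensation by the excess of dialdehyde; the hindered 11Z isomer (H-10 against 13-CH3) relaxes to E on warming.

**Step 6**
Reactants: 14 C25 aldehyde; 6 ε-C15 salt
Product: 17 (6'R)-β,ε-carotene (all-E α-carotene), via ε-C15 ylide 15 (not isolated), via 11'Z carotene 16 (not isolated)
Conditions: 14 + 6 (1.2 equiv), CH2Cl2, 0 °C; NaOMe/MeOH (1.25 equiv) dropwise; → rt; then n-heptane, 90 °C, Ar, dark; crystallise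
Reagents that add atoms: none
Why: Wittig olefination; methoxide is far too weak to remove the doubly allylic H-6', so the 6'R centre from 1 is kept, and heating converts the hindered 11'Z isomer to all-E.

**Step 7**
Reactants: 17 (6'R)-β,ε-carotene; 18 potassium peroxymonosulfate
Product: 20 (5R,8R,6'R)-5,8-epoxy-5,8-dihydro-β,ε-carotene (flavochrome; the target), via (5R,6S,6'R)-5,6-epoxide 19 (not isolated)
Conditions: (a) Shi's D-glucose-derived N-(4-methylphenyl) spiro-oxazolidinone ketone (C17H19NO6, 30 mol %), KHSO5 (as 2KHSO5·KHSO4·K2SO4, 1.1 equiv), K2CO3, Bu4NHSO4 (5 mol %), DME/DMM–aq. buffer pH 8–9, −10 °C, Ar, dark, to ca. 70% conversion; (b) toluene extract dried over K2CO3, (PhO)2P(O)OH (5 mol %), toluene, −40 °C, 30 min; Et3N; Et3N-deactivated silica, then HPLC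
Reagents that add atoms: potassium peroxymonosulfate (18), [K+].[O-]S(=O)(=O)OO
Why: Proposed new method: the twisted tetrasubstituted C5=C6 bond is the most electron-rich olefin of 17 and the one peracids attack in carotenes, so the electrophilic chiral dioxirane (Shi epoxidation; closest precedent is this ketone class on aryl-conjugated cis and tetrasubstituted olefins) should epoxidise it first, with the polyenyl group beside the oxazolidinone in the spiro transition state so that oxygen arrives on the face giving (5R,6S) (the sense known for 1-phenylcyclohexene → (R,R)-oxide and cis-β-methylstyrene → (1R,2S)-oxide, both of which map onto 5R,6S); the weak acid in a non-polar solvent then opens C6–O to a contact ion pair in which the oxygen kept on C5 closes on C8 from the face it left (suprafacial 1,3-oxygen shift, the 5,6-epoxide → 5,8-furanoid rearrangement), which retains 5R and, with the 7E geometry, gives 8R, any 8-epimer being removed by chromatography.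

**Compound list**
1 | (R)-(+)-α-ionone, (3E)-4-[(1R)-2,6,6-trimethylcyclohex-2-en-1-yl]but-3-en-2-one | CC1=CCCC(C)(C)[C@H]1/C=C/C(C)=O | starting material
2 | vinylmagnesium bromide | C=C[Mg]Br | starting material
3 | bromomagnesium alkoxide of vinyl-α-ionol (not isolated) | CC1=CCCC(C)(C)[C@H]1/C=C/C(C)(C=C)O[Mg]Br | intermediate
4 | vinyl-α-ionol, (1E)-3-methyl-1-[(1R)-2,6,6-trimethylcyclohex-2-en-1-yl]penta-1,4-dien-3-ol (C3 epimers) | CC1=CCCC(C)(C)[C@H]1/C=C/C(C)(O)C=C | intermediate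
5 | triphenylphosphine hydrobromide | [Br-].[PH+](c1ccccc1)(c1ccccc1)c1ccccc1 | starting material
6 | [(2E,4E)-3-methyl-5-[(1R)-2,6,6-trimethylcyclohex-2-en-1-yl]penta-2,4-dien-1-yl]triphenylphosphonium bromide | CC1=CCCC(C)(C)[C@H]1/C=C/C(C)=C/C[P+](c1ccccc1)(c1ccccc1)c1ccccc1.[Br-] | intermediate
7 | β-ionone, (3E)-4-(2,6,6-trimethylcyclohex-1-en-1-yl)but-3-en-2-one | CC1=C(/C=C/C(C)=O)C(C)(C)CCC1 | starting material
8 | bromomagnesium alkoxide of vinyl-β-ionol (not isolated) | CC1=C(/C=C/C(C)(C=C)O[Mg]Br)C(C)(C)CCC1 | intermediate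
9 | vinyl-β-ionol, (1E)-3-methyl-1-(2,6,6-trimethylcyclohex-1-en-1-yl)penta-1,4-dien-3-ol (racemic) | CC1=C(/C=C/C(C)(O)C=C)C(C)(C)CCC1 | intermediate
10 | [(2E,4E)-3-methyl-5-(2,6,6-trimethylcyclohex-1-en-1-yl)penta-2,4-dien-1-yl]triphenylphosphonium bromide | CC1=C(/C=C/C(C)=C/C[P+](c2ccccc2)(c2ccccc2)c2ccccc2)C(C)(C)CCC1.[Br-] | intermediate
11 | (2E,4E,6E)-2,7-dimethylocta-2,4,6-trienedial | O=C/C(C)=C/C=C/C=C(C)/C=O | starting material
12 | β-C15 triphenylphosphonium ylide (not isolated) | CC1=C(/C=C/C(C)=C/C=P(c2ccccc2)(c2ccccc2)c2ccccc2)C(C)(C)CCC1 | intermediate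
13 | (11Z)-12'-apo-β-caroten-12'-al (not isolated) | CC1=C(/C=C/C(C)=C/C=C\C(C)=C\C=C\C=C(C)\C=O)C(C)(C)CCC1 | intermediate
14 | all-E 12'-apo-β-caroten-12'-al | CC1=C(/C=C/C(C)=C/C=C/C(C)=C/C=C/C=C(C)/C=O)C(C)(C)CCC1 | intermediate
15 | ε-C15 triphenylphosphonium ylide, 6R (not isolated) | CC1=CCCC(C)(C)[C@H]1/C=C/C(C)=C/C=P(c1ccccc1)(c1ccccc1)c1ccccc1 | intermediate
16 | (11'Z,6'R)-β,ε-carotene (not isolated) | CC1=CCCC(C)(C)[C@H]1/C=C/C(C)=C/C=C\C(C)=C\C=C\C=C(C)\C=C\C=C(C)\C=C\C1=C(C)CCCC1(C)C | intermediate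
17 | (6'R)-β,ε-carotene, all-E (α-carotene) | CC1=CCCC(C)(C)[C@H]1/C=C/C(C)=C/C=C/C(C)=C/C=C/C=C(C)/C=C/C=C(C)/C=C/C1=C(C)CCCC1(C)C | intermediate
18 | potassium peroxymonosulfate | [K+].[O-]S(=O)(=O)OO | starting material
19 | (5R,6S,6'R)-5,6-epoxy-5,6-dihydro-β,ε-carotene (not isolated) | CC1=CCCC(C)(C)[C@H]1/C=C/C(C)=C/C=C/C(C)=C/C=C/C=C(C)/C=C/C=C(C)/C=C/[C@@]12O[C@]1(C)CCCC2(C)C | intermediate
20 | (5R,8R,6'R)-5,8-epoxy-5,8-dihydro-β,ε-carotene (flavochrome) | CC1=CCCC(C)(C)[C@H]1/C=C/C(C)=C/C=C/C(C)=C/C=C/C=C(C)/C=C/C=C(\C)[C@H]1C=C2C(C)(C)CCC[C@@]2(C)O1 | target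

**Totals**
Total steps: 7. Longest linear sequence: 5 (7 → 9 → 10 → 14 → 17 → 20; steps 3, 4, 5, 6, 7).

**Three steps most likely to fail**

Step 7 (most likely). The face selectivity of the chiral dioxirane on a tetrasubstituted polyenyl olefin is untested, the ε-ring and chain double bonds may compete, and the C8 ratio could approach 1:1.
The fallback brings the oxirane in with secured configuration and builds the C40 epoxide by Wittig coupling. It sets out from salt 6 (with dialdehyde 11) and comes back at epoxide 19, which is then isolated and given only the acid stage of step 7. Ylide 15 from 6 and an excess of 11, under the conditions of step 5, give (6R)-12'-apo-ε-caroten-12'-al F1. NaBH4 (EtOH, 0 °C) reduces it to (6R)-12'-apo-ε-caroten-12'-ol F2, and PPh3·HBr (5) converts that into the C25 triphenylphosphonium bromide F3. Separately, bought β-cyclogeraniol F4 undergoes Sharpless epoxidation (Ti(OiPr)4, D-(−)-diethyl tartrate, t-BuOOH, 4 Å sieves, CH2Cl2, −20 °C) to [(1R,6R)-2,2,6-trimethyl-7-oxabicyclo[4.1.0]heptan-1-yl]methanol F5. Oxidation (SO3·pyridine, DMSO, Et3N) gives (1S,6R)-2,2,6-trimethyl-7-oxabicyclo[4.1.0]heptane-1-carbaldehyde F6. Horner–Wadsworth–Emmons reaction with bought diethyl [(2E)-3-cyano-2-methylprop-2-en-1-yl]phosphonate F7 (NaH, THF) gives the C15 epoxy dienenitrile F8, and i-Bu2AlH (−78 °C, then wet silica) gives the C15 epoxy dienal F9. F3 and F9 are coupled under the conditions of step 6 to give 19. In the acid stage on isolated 19, any (5R,8S,6'R)-5,8-epoxy-5,8-dihydro-β,ε-carotene F10 is separated by HPLC and re-equilibrated at C8 by a second exposure to the same acid at 0 °C.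

Step 5. Mono-olefination of a symmetrical dialdehyde is statistical; double condensation gives β-carotene and wastes 10.
The fallback desymmetrises the dialdehyde by protection. It sets out from 11 and comes back at 14. Bought 2,2-dimethylpropane-1,3-diol F11 (1 equiv, pyridinium p-toluenesulfonate cat., toluene) converts 11 into the mono-acetal (2E,4E,6E)-7-(5,5-dimethyl-1,3-dioxan-2-yl)-2-methylocta-2,4,6-trienal F12; bis-acetal and unchanged 11 are separated and re-equilibrated. Ylide 12 from 10, now used in slight excess under the conditions of step 5, gives the C25 acetal F13, and dilute aqueous oxalic acid in acetone unmasks 14.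

Step 2. A pentadienyl cation is generated next to the 6R centre under acid; possible outcomes are loss of ee, migration of the ε-ring double bond, or a poor 2E/2Z ratio.
The fallback builds the C15 chain by olefination and forms the salt under neutral conditions. It sets out from 1 and comes back at 6. Horner–Wadsworth–Emmons reaction of 1 with bought triethyl phosphonoacetate F14 (NaH, THF) gives ethyl (2E,4E)-3-methyl-5-[(1R)-2,6,6-trimethylcyclohex-2-en-1-yl]penta-2,4-dienoate F15 (2Z isomer removed). i-Bu2AlH (−78 °C) gives the allylic alcohol F16, and CBr4/PPh3 (CH2Cl2, −20 °C) gives the allylic bromide F17. F17 is not stored but treated at once with PPh3 (toluene, rt) to give 6 by SN2 displacement.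

**Further compounds**
F1 | step 7 | (6R)-12'-apo-ε-caroten-12'-al | CC1=CCCC(C)(C)[C@H]1/C=C/C(C)=C/C=C/C(C)=C/C=C/C=C(C)/C=O
F2 | step 7 | (6R)-12'-apo-ε-caroten-12'-ol | CC1=CCCC(C)(C)[C@H]1/C=C/C(C)=C/C=C/C(C)=C/C=C/C=C(C)/CO
F3 | step 7 | [(6R)-12'-apo-ε-caroten-12'-yl]triphenylphosphonium bromide | CC1=CCCC(C)(C)[C@H]1/C=C/C(C)=C/C=C/C(C)=C/C=C/C=C(C)/C[P+](c1ccccc1)(c1ccccc1)c1ccccc1.[Br-]
F4 | step 7 | β-cyclogeraniol, (2,6,6-trimethylcyclohex-1-en-1-yl)methanol (bought) | CC1=C(CO)C(C)(C)CCC1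
F5 | step 7 | [(1R,6R)-2,2,6-trimethyl-7-oxabicyclo[4.1.0]heptan-1-yl]methanol | OC[C@@]12O[C@]1(C)CCCC2(C)C
F6 | step 7 | (1S,6R)-2,2,6-trimethyl-7-oxabicyclo[4.1.0]heptane-1-carbaldehyde | O=C[C@@]12O[C@]1(C)CCCC2(C)C
F7 | step 7 | diethyl [(2E)-3-cyano-2-methylprop-2-en-1-yl]phosphonate (bought) | CCOP(=O)(OCC)C/C(C)=C/C#N
F8 | step 7 | (2E,4E)-3-methyl-5-[(1S,6R)-2,2,6-trimethyl-7-oxabicyclo[4.1.0]heptan-1-yl]penta-2,4-dienenitrile | N#C/C=C(C)/C=C/[C@@]12O[C@]1(C)CCCC2(C)C
F9 | step 7 | (2E,4E)-3-methyl-5-[(1S,6R)-2,2,6-trimethyl-7-oxabicyclo[4.1.0]heptan-1-yl]penta-2,4-dienal | O=C/C=C(C)/C=C/[C@@]12O[C@]1(C)CCCC2(C)C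
F10 | step 7 | (5R,8S,6'R)-5,8-epoxy-5,8-dihydro-β,ε-carotene | CC1=CCCC(C)(C)[C@H]1/C=C/C(C)=C/C=C/C(C)=C/C=C/C=C(C)/C=C/C=C(\C)[C@@H]1C=C2C(C)(C)CCC[C@@]2(C)O1
F11 | step 5 | 2,2-dimethylpropane-1,3-diol (bought) | OCC(C)(C)CO
F12 | step 5 | (2E,4E,6E)-7-(5,5-dimethyl-1,3-dioxan-2-yl)-2-methylocta-2,4,6-trienal | O=C/C(C)=C/C=C/C=C(C)/C1OCC(C)(C)CO1
F13 | step 5 | 12'-apo-β-caroten-12'-al 2,2-dimethylpropane-1,3-diyl acetal | CC1=C(/C=C/C(C)=C/C=C/C(C)=C/C=C/C=C(C)/C2OCC(C)(C)CO2)C(C)(C)CCC1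
F14 | step 2 | triethyl phosphonoacetate (bought) | CCOC(=O)CP(=O)(OCC)OCC
F15 | step 2 | ethyl (2E,4E)-3-methyl-5-[(1R)-2,6,6-trimethylcyclohex-2-en-1-yl]penta-2,4-dienoate | CC1=CCCC(C)(C)[C@H]1/C=C/C(C)=C/C(=O)OCC
F16 | step 2 | (2E,4E)-3-methyl-5-[(1R)-2,6,6-trimethylcyclohex-2-en-1-yl]penta-2,4-dien-1-ol | CC1=CCCC(C)(C)[C@H]1/C=C/C(C)=C/CO
F17 | step 2 | (6R)-6-[(1E,3E)-5-bromo-3-methylpenta-1,3-dien-1-yl]-1,5,5-trimethylcyclohex-1-ene | CC1=CCCC(C)(C)[C@H]1/C=C/C(C)=C/CBr
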